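## Structural features

The target is built from two benzene rings, A and B, joined only by a diaryl ether oxygen between C6 of ring A and C1' of ring B; there is no further ring. Ring A is a benzoic acid with four contiguous substituents: CO2H at C1, OMe at C2, the (1S)-1-hydroxy-3-methylbutyl chain at C3 and the aryloxy group at C6, with hydrogen at C4 and C5. Ring B carries the ether oxygen at C1' between a free phenol at C2' and a hydroxymethyl group at C6', and a methyl group at C4'. The only stereocenter is the benzylic carbinol carbon of the side chain (S); it has no stereogenic neighbour, so only absolute control is needed. Fragile groups are that carbinol (ortho to OMe and para to the aryloxy oxygen, so it would ionise under acid), the ring B benzylic alcohol (ortho to the ether oxygen and within reach of the CO2H group, eight-membered lactone), and the electron-rich ring B phenol. The real difficulty is the congestion around the ether bond: C1' is substituted at both ortho positions, and C6 lies next to the carboxyl-bearing C1, which is itself wedged between two oxygen-bearing carbons. The key step exploits exactly this: the ether oxygen (C6) and the carboxyl carbon (on C1) stand on neighbouring ring carbons with the C2 methoxy group beside C1, so both can be delivered across the triple bond of a C1≡C6 aryne of ring A whose polarisation is fixed by that methoxy group.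

## Logic of the disconnections

24 ⇒ 23 ⇒ 22. The bonds cut are two O–Si bonds and one O–allyl bond. The two benzylic alcohols and the ring B phenol have to be masked while an aryl anion is generated, and these groups leave under buffered fluoride and neutral conditions with zerovalent palladium. The demand is that no acid strong enough to ionise the carbinol at the stereocenter is used at the end.

22 ⇒ 12 + 18 + CO2. The bonds cut are C6–O (ether) and C1–CO2H of ring A, two neighbouring bonds that are the most hindered in the molecule. In one sentence: aryne 20, released from 12, takes up phenoxide 19 and CO2 across its triple bond. The gain is that the contiguously tetrasubstituted ring A and the triply ortho-flanked ether collapse to a phenol, a silylaryl triflate and CO2, and the acid is obtained free. The demands are that 19 adds through oxygen at the aryne carbon distal to OMe, and that 21 is carboxylated faster than it is protonated.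

12 ⇒ 10 ⇒ 6. The bonds cut are O–S (triflate) and C–Si at the carbon between the two oxygen substituents. This position is the one place on 6 where two directing groups cooperate, so the aryne precursor follows from one metalation and one exchange of the group on oxygen. The demand is lithiation only at that site, with no deprotonation at the benzylic C–H of the stereocenter.

6 ⇒ 5 ⇒ 4 ⇒ 2 ⇒ 1. The bonds cut are O–Si, then (after adding back the alkene) the C–C bond between the carbinol carbon and the side-chain CH2, then the carbamate C–O bond. Cutting here sets the single stereocenter by reagent control on a simple aldehyde, before any congestion exists. The carbamate of 2 serves as phenol protection in this step and as directing group later. The demand is high facial selectivity in the addition to 2 and survival of the N–H carbamate.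

18 ⇒ 17 ⇒ 16 ⇒ 14 ⇒ 13. The bonds cut are O–Si, then the functional group change CH2OH ⇒ CHO, then O–allyl, then the change OH ⇒ OMe. The reason is that 13 already has the ring B substitution pattern. The demand is that the two phenolic oxygens of 14 are told apart (through dianion 15), and that the primary alcohol of 17 is silylated in preference to the phenol.

## Other disconnections considered

Alternative 1: The cut is the C6–O bond alone, in the polar sense; this is the first plan that comes to mind. The forward key step would be nucleophilic aromatic substitution (or a copper-mediated Ullmann coupling) of 18 on methyl 6-fluoro-2-methoxy-3-(3-methylbutanoyl)benzoate A1, whose fluoride is activated by the ortho ester and the para ketone. This would give keto ester A2, followed by enantioselective ketone reduction and ester hydrolysis. The chosen plan is preferred for these reasons: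
- A1 already holds all four contiguous substituents of ring A, so the hard part is only moved into a building block.
- The substitution must join a di-ortho-substituted phenoxide to a carbon next to an ester.
- The stereocenter would be set late on a bulky substrate.
- The ester of A2, flanked by two ortho groups, would have to be hydrolysed in the presence of two benzylic alcohols.

Alternative 2: The cut is again C6–O, but made intramolecularly by O→O aryl migration. The forward key step would be a Smiles rearrangement of depside A3 (base, dipolar aprotic solvent) to the diaryl ether acid A4, followed by reduction of the formyl group. The grounds against it are: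
- The migrating ring of A3 has only one activating formyl group at the ipso carbon, opposed by an ortho alkoxy and a para methyl donor, so the spiro Meisenheimer intermediate is poorly stabilised.
- A3 requires esterification of a 2,6-disubstituted benzoic acid with a di-ortho-substituted phenol.
- Ester cleavage competes under the basic conditions.
- Ring A must again be fully assembled beforehand.

Alternative 3: The cut follows the presumed biosynthesis: C6–O is formed and the bond between the ketone carbon and C1' of a benzophenone is broken. The forward key step would be oxidative dearomatising spirocyclisation of benzophenone A5 to spirodienone A6, followed by retro-Claisen opening with hydroxide, which would lead directly to 23. The grounds against it are: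
- A5 is a benzophenone with four ortho substituents, harder to assemble than the ether it is meant to produce.
- The oxidation must be steered to the acyl-bearing ipso carbon ortho to the phenol.
- A6 is a cyclohexa-2,4-dienone, a class prone to Diels–Alder dimerisation.
- The step count is higher.

Key step: step 11

Assumption: the stereodescriptor of the SMILES string is read as the S configuration at the carbinol carbon (priorities OH > aryl > CH2 > H), and 1 and 13 are taken to be commercially available.

## Steps

Step 1
Reactants: 1 4-hydroxy-2-methoxybenzaldehyde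
Product: 2 4-formyl-3-methoxyphenyl propan-2-ylcarbamate
Conditions: i-PrNCO, Et3N (cat.), CH2Cl2, rt
Reagents that add atoms: isopropyl isocyanate, CC(C)N=C=O
Why: Base-catalysed addition of the phenol to the isocyanate (O-carbamoylation); the N-monosubstituted carbamate masks the phenol now, directs metalation in step 5 and can be removed under mild base in step 6.

Step 2
Reactants: 2 4-formyl-3-methoxyphenyl propan-2-ylcarbamate
Product: 4 4-[(1S)-1-hydroxy-3-methylbut-3-en-1-yl]-3-methoxyphenyl propan-2-ylcarbamate, via borinate ester 3 (not isolated)
Conditions: (−)-Ipc2BOMe, 2-methylallylMgCl, Et2O, 0 °C; then 2, −78 °C; then HOCH2CH2NH2, rt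
Reagents that add atoms: 2-methylallylmagnesium chloride, CC(=C)C[Mg]Cl
Why: Brown asymmetric allylboration through a chair Zimmerman–Traxler transition state; the reagent derived from (+)-α-pinene should deliver the 2-methylallyl group to the si face of the aldehyde, which gives the S carbinol (aryl ranks above CH2), the same sense as with benzaldehyde. The non-basic allylborane should leave the N–H carbamate alone, and the ethanolamine work-up releases the alcohol without strong base.

Step 3
Reactants: 4 4-[(1S)-1-hydroxy-3-methylbut-3-en-1-yl]-3-methoxyphenyl propan-2-ylcarbamate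
Product: 5 4-[(1S)-1-hydroxy-3-methylbutyl]-3-methoxyphenyl propan-2-ylcarbamate
Conditions: H2 (1 atm), 5% Pt/C, EtOAc, rt
Reagents that add atoms: none
Why: Heterogeneous catalytic hydrogenation of the 1,1-disubstituted alkene; platinum in a neutral solvent is chosen so that the electron-rich benzylic C–O bond is not hydrogenolysed, and the stereocenter is not involved.

Step 4
Reactants: 5 4-[(1S)-1-hydroxy-3-methylbutyl]-3-methoxyphenyl propan-2-ylcarbamate
Product: 6 4-[(1S)-1-{[tert-butyl(dimethyl)silyl]oxy}-3-methylbutyl]-3-methoxyphenyl propan-2-ylcarbamate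
Conditions: TBSCl, imidazole, DMF, rt → 40 °C
Reagents that add atoms: tert-butyldimethylsilyl chloride, CC(C)(C)[Si](C)(C)Cl
Why: Silyl ether formation at the secondary alcohol; the silyl ether removes the only proton source of this fragment and should withstand organolithium, amine base and fluoride at room temperature.

Step 5
Reactants: 6 4-[(1S)-1-{[tert-butyl(dimethyl)silyl]oxy}-3-methylbutyl]-3-methoxyphenyl propan-2-ylcarbamate
Product: 10 4-[(1S)-1-{[tert-butyl(dimethyl)silyl]oxy}-3-methylbutyl]-3-methoxy-2-(trimethylsilyl)phenyl propan-2-ylcarbamate, via N-silyl carbamate 7 (not isolated), via aryllithium 8 (not isolated), via bis-silyl carbamate 9 (not isolated)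
Conditions: TBSOTf, TMEDA, Et2O, 0 °C → rt; n-BuLi, TMEDA, −78 °C; TMSCl, −78 °C → rt; aq. NaHSO4, 0 °C
Reagents that add atoms: chlorotrimethylsilane, C[Si](C)(C)Cl
Why: Directed ortho-metalation: transient N-silylation masks the N–H, n-BuLi/TMEDA should remove the proton between the carbamate and methoxy groups (two cooperating directing groups), and TMSCl traps the aryllithium at −78 °C before an anionic ortho-Fries shift can set in. The benzylic C–H next to the silyloxy group is much less acidic at this temperature, so the configuration should be kept; aqueous work-up cleaves the N–Si bond.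

Step 6
Reactants: 10 4-[(1S)-1-{[tert-butyl(dimethyl)silyl]oxy}-3-methylbutyl]-3-methoxy-2-(trimethylsilyl)phenyl propan-2-ylcarbamate
Product: 12 4-[(1S)-1-{[tert-butyl(dimethyl)silyl]oxy}-3-methylbutyl]-3-methoxy-2-(trimethylsilyl)phenyl trifluoromethanesulfonate, via phenol 11 (not isolated)
Conditions: Et2NH, DBU, MeCN, 40 °C; then PhNTf2, rt
Reagents that add atoms: N-phenylbis(trifluoromethanesulfonimide), O=S(=O)(N(c1ccccc1)S(=O)(=O)C(F)(F)F)C(F)(F)F
Why: E1cB cleavage of the N-monosubstituted carbamate (the isocyanate is scavenged by Et2NH as a urea), then O-sulfonylation of the phenoxide in the same flask. No acid is used, so neither the aryl–silicon bond nor the benzylic silyl ether should suffer.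

Step 7
Reactants: 13 2-hydroxy-3-methoxy-5-methylbenzaldehyde
Product: 14 2,3-dihydroxy-5-methylbenzaldehyde
Conditions: BBr3, CH2Cl2, −78 °C → rt; H2O
Reagents that add atoms: none
Why: Lewis-acid O-demethylation of an aryl methyl ether (boron coordinates the ether oxygen, bromide removes the methyl group); the aldehyde and the ring methyl group are inert.

Step 8
Reactants: 14 2,3-dihydroxy-5-methylbenzaldehyde
Product: 16 2-hydroxy-5-methyl-3-(prop-2-en-1-yloxy)benzaldehyde, via disodium salt 15 (not isolated)
Conditions: NaH (2.2 equiv), DMSO/THF, rt; allyl bromide (1.0 equiv), rt; aq. HCl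
Reagents that add atoms: allyl bromide, C=CCBr
Why: Williamson etherification of a dianion: the 2-phenoxide is conjugated with and chelated to the formyl group, so the 3-phenoxide is the more nucleophilic oxygen and should take the single equivalent of allyl bromide.

Step 9
Reactants: 16 2-hydroxy-5-methyl-3-(prop-2-en-1-yloxy)benzaldehyde
Product: 17 2-(hydroxymethyl)-4-methyl-6-(prop-2-en-1-yloxy)phenol
Conditions: NaBH4, MeOH, 0 °C
Reagents that add atoms: none
Why: Hydride reduction of the aldehyde to the primary alcohol; the allyl ether is inert, and the low temperature avoids quinone methide formation from the salicyl alcohol.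

Step 10
Reactants: 17 2-(hydroxymethyl)-4-methyl-6-(prop-2-en-1-yloxy)phenol
Product: 18 2-({[tert-butyl(dimethyl)silyl]oxy}methyl)-4-methyl-6-(prop-2-en-1-yloxy)phenol
Conditions: TBSCl (1.05 equiv), imidazole, CH2Cl2, 0 °C
Reagents that add atoms: tert-butyldimethylsilyl chloride, CC(C)(C)[Si](C)(C)Cl
Why: Chemoselective silylation: the primary aliphatic alcohol should react ahead of the hindered phenol, which is flanked on both sides and hydrogen-bonded; an alkyl silyl ether is also the thermodynamically preferred site next to a phenol.

Step 11
Reactants: 12 4-[(1S)-1-{[tert-butyl(dimethyl)silyl]oxy}-3-methylbutyl]-3-methoxy-2-(trimethylsilyl)phenyl trifluoromethanesulfonate; 18 2-({[tert-butyl(dimethyl)silyl]oxy}methyl)-4-methyl-6-(prop-2-en-1-yloxy)phenol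
Product: 22 6-[2-({[tert-butyl(dimethyl)silyl]oxy}methyl)-4-methyl-6-(prop-2-en-1-yloxy)phenoxy]-3-[(1S)-1-{[tert-butyl(dimethyl)silyl]oxy}-3-methylbutyl]-2-methoxybenzoic acid, via potassium phenoxide 19 (not isolated), via aryne 20 (not isolated), via aryl anion 21 (not isolated)
Conditions: 18, KH, THF, 0 °C; then 12, KF, 18-crown-6, CO2 (1 atm), THF, 0 °C → rt; aq. HCl (pH 3)
Reagents that add atoms: carbon dioxide, O=C=O
Why: Proposed new method: an aryne three-component coupling in which fluoride (KF/18-crown-6) desilylates 12 and expels triflate to give aryne 20, phenoxide 19 adds through oxygen to the aryne carbon distal to the methoxy group (C6 of ring A), and the resulting aryl anion 21, located at C1 between the methoxy and the new aryloxy group, is carboxylated by dissolved CO2, so that acidification gives 22. The closest known reaction types are the three-component coupling of arynes, amines and CO2 to anthranilic acids (same fluoride conditions, same capture of the aryne-derived aryl anion by CO2), the O-arylation of phenols by ortho-silylaryl triflates, and the salicylate/aryne annulation to xanthones, in which this kind of 2-aryloxyaryl anion is intercepted by a carbonyl group; what has not been shown is an anionic oxygen nucleophile as first component with CO2 as third. No ring is closed and no stereocenter is formed; the silyl-protected carbinol is remote and is not touched. The regiochemistry rests on the methoxy group beside the triple bond: its inductive pull distorts the aryne so that the distal carbon is the flatter, more electrophilic one and the developing negative charge is placed next to oxygen (aryne distortion model), the known behaviour of 3-methoxybenzyne. The ring B phenoxide is blocked at both ortho positions and at the para position, so only O-arylation is open. The step needs carboxylation of 21 to outrun protonation, which the aprotic medium (phenoxide preformed with KH, so no conjugate acid is left) and the potassium chelate between two ortho oxygens should favour, and it needs phenoxide addition to outrun reversible carbonate formation from 19 and CO2, which the hindered phenoxide and a low CO2 pressure should favour.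

Step 12
Reactants: 22 6-[2-({[tert-butyl(dimethyl)silyl]oxy}methyl)-4-methyl-6-(prop-2-en-1-yloxy)phenoxy]-3-[(1S)-1-{[tert-butyl(dimethyl)silyl]oxy}-3-methylbutyl]-2-methoxybenzoic acid
Product: 23 6-[2-({[tert-butyl(dimethyl)silyl]oxy}methyl)-6-hydroxy-4-methylphenoxy]-3-[(1S)-1-{[tert-butyl(dimethyl)silyl]oxy}-3-methylbutyl]-2-methoxybenzoic acid
Conditions: Pd(PPh3)4 (cat.), morpholine, THF, rt
Reagents that add atoms: none
Why: Tsuji–Trost-type deallylation: zerovalent palladium ionises the aryl allyl ether to a π-allyl complex of divalent palladium and morpholine takes up the allyl group irreversibly; silyl ethers, the acid and the stereocenter are not touched under these neutral conditions.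

Step 13
Reactants: 23 6-[2-({[tert-butyl(dimethyl)silyl]oxy}methyl)-6-hydroxy-4-methylphenoxy]-3-[(1S)-1-{[tert-butyl(dimethyl)silyl]oxy}-3-methylbutyl]-2-methoxybenzoic acid
Product: 24 6-[2-hydroxy-6-(hydroxymethyl)-4-methylphenoxy]-3-[(1S)-1-hydroxy-3-methylbutyl]-2-methoxybenzoic acid (CNP0221397.1)
Conditions: TBAF, AcOH, THF, rt → 40 °C
Reagents that add atoms: none
Why: Fluoride-induced cleavage of both silyl ethers (Si–F bond formation), buffered with AcOH so that neither strong base nor strong acid meets the benzylic alcohols. The C–O bond at the stereocenter is not broken, so the S configuration set in step 2 is carried into the target.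

## Compound list

1 | 4-hydroxy-2-methoxybenzaldehyde | COc1cc(O)ccc1C=O | starting material
2 | 4-formyl-3-methoxyphenyl propan-2-ylcarbamate | COc1cc(OC(=O)NC(C)C)ccc1C=O | intermediate
3 | O-(diisopinocampheylboryl) ether of 4 (borinate ester, isopinocampheyl groups from (+)-α-pinene) | COc1cc(OC(=O)NC(C)C)ccc1[C@@H](OB([C@@H]2C[C@@H]3C[C@H]([C@H]2C)C3(C)C)[C@@H]2C[C@@H]3C[C@H]([C@H]2C)C3(C)C)CC(C)=C | intermediate
4 | 4-[(1S)-1-hydroxy-3-methylbut-3-en-1-yl]-3-methoxyphenyl propan-2-ylcarbamate | COc1cc(OC(=O)NC(C)C)ccc1[C@@H](O)CC(C)=C | intermediate
5 | 4-[(1S)-1-hydroxy-3-methylbutyl]-3-methoxyphenyl propan-2-ylcarbamate | COc1cc(OC(=O)NC(C)C)ccc1[C@@H](O)CC(C)C | intermediate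
6 | 4-[(1S)-1-{[tert-butyl(dimethyl)silyl]oxy}-3-methylbutyl]-3-methoxyphenyl propan-2-ylcarbamate | COc1cc(OC(=O)NC(C)C)ccc1[C@@H](O[Si](C)(C)C(C)(C)C)CC(C)C | intermediate
7 | N-[tert-butyl(dimethyl)silyl] derivative of 6 | COc1cc(OC(=O)N(C(C)C)[Si](C)(C)C(C)(C)C)ccc1[C@@H](O[Si](C)(C)C(C)(C)C)CC(C)C | intermediate
8 | 2-lithio derivative of 7 (lithium between the carbamate and methoxy groups) | COc1c([Li])c(OC(=O)N(C(C)C)[Si](C)(C)C(C)(C)C)ccc1[C@@H](O[Si](C)(C)C(C)(C)C)CC(C)C | intermediate
9 | 2-(trimethylsilyl) derivative of 7 | COc1c([Si](C)(C)C)c(OC(=O)N(C(C)C)[Si](C)(C)C(C)(C)C)ccc1[C@@H](O[Si](C)(C)C(C)(C)C)CC(C)C | intermediate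
10 | 4-[(1S)-1-{[tert-butyl(dimethyl)silyl]oxy}-3-methylbutyl]-3-methoxy-2-(trimethylsilyl)phenyl propan-2-ylcarbamate | COc1c([Si](C)(C)C)c(OC(=O)NC(C)C)ccc1[C@@H](O[Si](C)(C)C(C)(C)C)CC(C)C | intermediate
11 | 4-[(1S)-1-{[tert-butyl(dimethyl)silyl]oxy}-3-methylbutyl]-3-methoxy-2-(trimethylsilyl)phenol | COc1c([Si](C)(C)C)c(O)ccc1[C@@H](O[Si](C)(C)C(C)(C)C)CC(C)C | intermediate
12 | 4-[(1S)-1-{[tert-butyl(dimethyl)silyl]oxy}-3-methylbutyl]-3-methoxy-2-(trimethylsilyl)phenyl trifluoromethanesulfonate | COc1c([Si](C)(C)C)c(OS(=O)(=O)C(F)(F)F)ccc1[C@@H](O[Si](C)(C)C(C)(C)C)CC(C)C | intermediate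
13 | 2-hydroxy-3-methoxy-5-methylbenzaldehyde | COc1cc(C)cc(C=O)c1O | starting material
14 | 2,3-dihydroxy-5-methylbenzaldehyde | Cc1cc(O)c(O)c(C=O)c1 | intermediate
15 | disodium 3-formyl-5-methylbenzene-1,2-bis(olate) | Cc1cc([O-])c([O-])c(C=O)c1.[Na+].[Na+] | intermediate
16 | 2-hydroxy-5-methyl-3-(prop-2-en-1-yloxy)benzaldehyde | C=CCOc1cc(C)cc(C=O)c1O | intermediate
17 | 2-(hydroxymethyl)-4-methyl-6-(prop-2-en-1-yloxy)phenol | C=CCOc1cc(C)cc(CO)c1O | intermediate
18 | 2-({[tert-butyl(dimethyl)silyl]oxy}methyl)-4-methyl-6-(prop-2-en-1-yloxy)phenol | C=CCOc1cc(C)cc(CO[Si](C)(C)C(C)(C)C)c1O | intermediate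
19 | potassium 2-({[tert-butyl(dimethyl)silyl]oxy}methyl)-4-methyl-6-(prop-2-en-1-yloxy)phenolate | C=CCOc1cc(C)cc(CO[Si](C)(C)C(C)(C)C)c1[O-].[K+] | intermediate
20 | 4-[(1S)-1-{[tert-butyl(dimethyl)silyl]oxy}-3-methylbutyl]-3-methoxy-1,2-didehydrobenzene (ring A aryne, triple bond between C1 and C6 of the target numbering) | COC1=C([C@@H](O[Si](C)(C)C(C)(C)C)CC(C)C)C=CC#C1 | intermediate
21 | potassium aryl anion of ring A (carbanion at C1, between the methoxy and aryloxy groups; 22 without CO2) | COc1c([C@@H](O[Si](C)(C)C(C)(C)C)CC(C)C)ccc(Oc2c(OCC=C)cc(C)cc2CO[Si](C)(C)C(C)(C)C)[c-]1.[K+] | intermediate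
22 | 6-[2-({[tert-butyl(dimethyl)silyl]oxy}methyl)-4-methyl-6-(prop-2-en-1-yloxy)phenoxy]-3-[(1S)-1-{[tert-butyl(dimethyl)silyl]oxy}-3-methylbutyl]-2-methoxybenzoic acid | COc1c([C@@H](O[Si](C)(C)C(C)(C)C)CC(C)C)ccc(Oc2c(OCC=C)cc(C)cc2CO[Si](C)(C)C(C)(C)C)c1C(=O)O | intermediate
23 | 6-[2-({[tert-butyl(dimethyl)silyl]oxy}methyl)-6-hydroxy-4-methylphenoxy]-3-[(1S)-1-{[tert-butyl(dimethyl)silyl]oxy}-3-methylbutyl]-2-methoxybenzoic acid | COc1c([C@@H](O[Si](C)(C)C(C)(C)C)CC(C)C)ccc(Oc2c(O)cc(C)cc2CO[Si](C)(C)C(C)(C)C)c1C(=O)O | intermediate
24 | 6-[2-hydroxy-6-(hydroxymethyl)-4-methylphenoxy]-3-[(1S)-1-hydroxy-3-methylbutyl]-2-methoxybenzoic acid | COc1c([C@@H](O)CC(C)C)ccc(Oc2c(O)cc(C)cc2CO)c1C(=O)O | target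

## Step count and least certain steps

Total step count: 13. Longest linear sequence: 9 (steps 1 to 6, then 11 to 13); steps 7 to 10 form the four-step ring B branch that joins in step 11.

**Step 11 (key step, proposed new method).** Two processes are most likely to go wrong:
- Protonation of the aryl anion instead of carboxylation, because an aryl anion with a potassium counter-ion is basic enough to take a proton from any trace acid or from the solvent.
- Capture of the phenoxide by CO2 as an aryl carbonate, which would add through a carbonate oxygen and end in acyl transfer instead of etherification.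

Fallback with known chemistry: setting out from 12 and 18, fluoride-induced O-arylation without CO2 (CsF, MeCN, rt, the aryl anion being protonated by the medium) would give the decarboxy diaryl ether F1 with the same regiochemistry. Directed ortho-lithiation of F1 at the single C–H flanked by the methoxy and aryloxy groups (n-BuLi, TMEDA, Et2O, 0 °C) would give the aryllithium F2, and its carboxylation with CO2 returns to the route at 22.

**Step 5.** Most likely to go wrong is the site of deprotonation. The methoxy group is buttressed by the bulky side chain, so lithiation at the unhindered ortho position on the other side of the carbamate, or at the benzylic C–H with loss of configuration, could compete. Fallback, which moves the silylation ahead of the stereocenter: setting out from 2, acetalisation with ethylene glycol (TsOH cat., benzene, reflux) would give the dioxolane F3. The N-silylation/lithiation/TMSCl sequence on F3 would give the silylated dioxolane F4, and mild hydrolysis (PPTS, wet acetone) the silylated aldehyde F5. Allylboration as in step 2 would give the homoallylic alcohol F6 and hydrogenation as in step 3 the saturated alcohol F7. Silylation as in step 4 returns to the route at 10.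

**Step 2.** Most likely to go wrong is poor facial selectivity with the ortho-methoxy aldehyde, or loss of the base-sensitive carbamate during work-up. Fallback, which replaces reagent-controlled C–C bond formation by catalyst-controlled ketone reduction: setting out from 2, zinc-mediated Barbier addition of 2-methylallyl bromide (Zn, THF/aq. NH4Cl) would give the racemic homoallylic alcohol F8. Hydrogenation would give the racemic saturated alcohol F9 and Dess–Martin oxidation the ketone F10. Asymmetric transfer hydrogenation with RuCl(p-cymene)[(S,S)-TsDPEN] in HCO2H/Et3N, which should give the S carbinol of an aryl alkyl ketone, returns to the route at 5.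

**Step 8.** Most likely to go wrong is alkylation at the wrong oxygen or at both, if the dianion is not fully formed or equilibrates with the monoanion. Fallback, which tells the oxygens apart by ring formation: setting out from 14, reduction (NaBH4, MeOH) would give the triol F11. Acetonide formation between the 2-hydroxyl and the hydroxymethyl group (2,2-dimethoxypropane, PPTS) would give the benzodioxine F12 with only the 3-hydroxyl free. Allylation (allyl bromide, K2CO3, DMF) would give the allyl ether F13, and mild aqueous acid (AcOH/H2O) returns to the route at 17.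

## Further compounds

F1 | step 11 | {[2-{3-methoxy-4-[(1S)-1-{[tert-butyl(dimethyl)silyl]oxy}-3-methylbutyl]phenoxy}-5-methyl-3-(prop-2-en-1-yloxy)benzyl]oxy}(tert-butyl)dimethylsilane (22 without the carboxyl group) | COc1c([C@@H](O[Si](C)(C)C(C)(C)C)CC(C)C)ccc(Oc2c(OCC=C)cc(C)cc2CO[Si](C)(C)C(C)(C)C)c1
F2 | step 11 | 2-lithio derivative of F1 (lithium between the methoxy and aryloxy groups) | COc1c([C@@H](O[Si](C)(C)C(C)(C)C)CC(C)C)ccc(Oc2c(OCC=C)cc(C)cc2CO[Si](C)(C)C(C)(C)C)c1[Li]
F3 | step 5 | 4-(1,3-dioxolan-2-yl)-3-methoxyphenyl propan-2-ylcarbamate | COc1cc(OC(=O)NC(C)C)ccc1C1OCCO1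
F4 | step 5 | 4-(1,3-dioxolan-2-yl)-3-methoxy-2-(trimethylsilyl)phenyl propan-2-ylcarbamate | COc1c([Si](C)(C)C)c(OC(=O)NC(C)C)ccc1C1OCCO1
F5 | step 5 | 4-formyl-3-methoxy-2-(trimethylsilyl)phenyl propan-2-ylcarbamate | COc1c([Si](C)(C)C)c(OC(=O)NC(C)C)ccc1C=O
F6 | step 5 | 4-[(1S)-1-hydroxy-3-methylbut-3-en-1-yl]-3-methoxy-2-(trimethylsilyl)phenyl propan-2-ylcarbamate | COc1c([Si](C)(C)C)c(OC(=O)NC(C)C)ccc1[C@@H](O)CC(C)=C
F7 | step 5 | 4-[(1S)-1-hydroxy-3-methylbutyl]-3-methoxy-2-(trimethylsilyl)phenyl propan-2-ylcarbamate | COc1c([Si](C)(C)C)c(OC(=O)NC(C)C)ccc1[C@@H](O)CC(C)C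
F8 | step 2 | racemic 4-(1-hydroxy-3-methylbut-3-en-1-yl)-3-methoxyphenyl propan-2-ylcarbamate | COc1cc(OC(=O)NC(C)C)ccc1C(O)CC(C)=C
F9 | step 2 | racemic 4-(1-hydroxy-3-methylbutyl)-3-methoxyphenyl propan-2-ylcarbamate | COc1cc(OC(=O)NC(C)C)ccc1C(O)CC(C)C
F10 | step 2 | 3-methoxy-4-(3-methylbutanoyl)phenyl propan-2-ylcarbamate | COc1cc(OC(=O)NC(C)C)ccc1C(=O)CC(C)C
F11 | step 8 | 3-(hydroxymethyl)-5-methylbenzene-1,2-diol | Cc1cc(O)c(O)c(CO)c1
F12 | step 8 | 2,2,6-trimethyl-4H-1,3-benzodioxin-8-ol | Cc1cc(O)c2OC(C)(C)OCc2c1
F13 | step 8 | 2,2,6-trimethyl-8-(prop-2-en-1-yloxy)-4H-1,3-benzodioxine | C=CCOc1cc(C)cc2COC(C)(C)Oc12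
A1 | alternative 1 | methyl 6-fluoro-2-methoxy-3-(3-methylbutanoyl)benzoate | COc1c(C(=O)CC(C)C)ccc(F)c1C(=O)OC
A2 | alternative 1 | methyl 6-[2-({[tert-butyl(dimethyl)silyl]oxy}methyl)-4-methyl-6-(prop-2-en-1-yloxy)phenoxy]-2-methoxy-3-(3-methylbutanoyl)benzoate | COc1c(C(=O)CC(C)C)ccc(Oc2c(OCC=C)cc(C)cc2CO[Si](C)(C)C(C)(C)C)c1C(=O)OC
A3 | alternative 2 | 2-formyl-4-methyl-6-(prop-2-en-1-yloxy)phenyl 3-[(1S)-1-{[tert-butyl(dimethyl)silyl]oxy}-3-methylbutyl]-6-hydroxy-2-methoxybenzoate (depside) | COc1c([C@@H](O[Si](C)(C)C(C)(C)C)CC(C)C)ccc(O)c1C(=O)Oc1c(OCC=C)cc(C)cc1C=O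
A4 | alternative 2 | 3-[(1S)-1-{[tert-butyl(dimethyl)silyl]oxy}-3-methylbutyl]-6-[2-formyl-4-methyl-6-(prop-2-en-1-yloxy)phenoxy]-2-methoxybenzoic acid | COc1c([C@@H](O[Si](C)(C)C(C)(C)C)CC(C)C)ccc(Oc2c(OCC=C)cc(C)cc2C=O)c1C(=O)O
A5 | alternative 3 | {3-[(1S)-1-{[tert-butyl(dimethyl)silyl]oxy}-3-methylbutyl]-6-hydroxy-2-methoxyphenyl}[2-({[tert-butyl(dimethyl)silyl]oxy}methyl)-6-hydroxy-4-methylphenyl]methanone | COc1c([C@@H](O[Si](C)(C)C(C)(C)C)CC(C)C)ccc(O)c1C(=O)c1c(O)cc(C)cc1CO[Si](C)(C)C(C)(C)C
A6 | alternative 3 | spiro[1-benzofuran-2(3H),1'-cyclohexa-3',5'-diene]-3,2'-dione carrying 4-methoxy, 5-[(1S)-1-(silyloxy)-3-methylbutyl], 4'-methyl and 6'-(silyloxymethyl) groups (mixture at the spiro carbon) | COc1c([C@@H](O[Si](C)(C)C(C)(C)C)CC(C)C)ccc2OC3(C(=O)C=C(C)C=C3CO[Si](C)(C)C(C)(C)C)C(=O)c12
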